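**Retrosynthetic overview**
1. Target 21 ⇐ hydrogenolysis of dibenzyl ester 20 ⇐ primary alcohol 16 + O-trifluoroacetyl-(R)-malic anhydride 18, opened regioselectively at the malate C1 carbonyl.
2. Lactone 15 ⇐ tertiary allylic formate 14: a ruthenium-catalysed intramolecular addition of the formyl C–H bond across the vinyl group makes the C4–C5 (CH2–C=O) bond of the oxolan-2-one and closes the ring.
3. Enabling feature: in the lactone ring (O1, quaternary C2, C3H2, C4H2, C5=O) the ring oxygen and the unsubstituted C3–C4 bridge both hang on the fully substituted C2, so an O-formyl group (O1–C5) and a vinyl group (C3=C4) can sit on one carbinol carbon that has no allylic hydrogen.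
4. Vinyl carbinol 13 ⇐ diethyl (S)-malate 4 + iodide 3: Fráter–Seebach anti-alkylation sets the side-chain centre (R); Seebach self-regeneration of stereocentres with a vinyl cation equivalent sets the quaternary centre (S) with retention.
5. Ring order: temporary 1,3-dioxolan-4-one (closed in step 5, opened in step 8), then the γ-butyrolactone (step 11); the anhydride ring of 18 is only a transient activating ring (steps 13 and 14).

Key step: step 11

Remark: sulfoxide 10 is carried as a mixture of epimers at sulfur, which is lost in step 7.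

Step 1
Reactants: 1 10-bromodecan-1-ol
Product: 2 [(10-bromodecyl)oxy](tert-butyl)diphenylsilane
Conditions: TBDPSCl, imidazole, DMF, 0 °C to rt
Reagents that add atoms: tert-butyl(chloro)diphenylsilane (TBDPSCl), CC(C)(C)[Si](Cl)(c1ccccc1)c1ccccc1
Why: Imidazole-promoted silylation of the primary alcohol installs a silyl ether that should survive the basic, acidic and thermal steps ahead and later be removed without touching benzyl esters.

Step 2
Reactants: 2 [(10-bromodecyl)oxy](tert-butyl)diphenylsilane
Product: 3 tert-butyl[(10-iododecyl)oxy]diphenylsilane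
Conditions: NaI, acetone, reflux
Reagents that add atoms: sodium iodide, [Na+].[I-]
Why: Finkelstein halide exchange (SN2, driven by precipitation of NaBr) supplies the more reactive primary iodide for the enolate alkylation.

Step 3
Reactants: 4 diethyl (S)-malate; 3 tert-butyl[(10-iododecyl)oxy]diphenylsilane
Product: 6 diethyl (2S,3R)-3-{10-[(tert-butyldiphenylsilyl)oxy]decyl}-2-hydroxybutanedioate, via dilithium alkoxide enolate 5 (not isolated)
Conditions: LiN(iPr)2 (2.2 equiv), THF, −78 to −20 °C; then 3, DMPU, −78 to 0 °C; AcOH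
Reagents that add atoms: none
Why: Fráter–Seebach alkylation, in which the chelated dilithium alkoxide enolate is attacked on the face opposite the ester group of the alkoxide carbon, so the new C3 centre should form as (R) (anti, 2S,3R) while C2 is untouched.

Step 4
Reactants: 6 diethyl (2S,3R)-3-{10-[(tert-butyldiphenylsilyl)oxy]decyl}-2-hydroxybutanedioate
Product: 7 (2S,3R)-3-{10-[(tert-butyldiphenylsilyl)oxy]decyl}-2-hydroxybutanedioic acid
Conditions: LiOH·H2O (4 equiv), THF/MeOH/H2O, 0 °C to rt; then 1 M HCl to pH 2–3 at 0 °C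
Reagents that add atoms: lithium hydroxide, [Li+].[OH-]
Why: Mild ester saponification should free both acids without epimerization, since each α-carbon is protected once its carboxylate has formed, and the silyl ether is stable to these conditions.

Step 5
Reactants: 7 (2S,3R)-3-{10-[(tert-butyldiphenylsilyl)oxy]decyl}-2-hydroxybutanedioic acid
Product: 8 (2R)-2-[(2S,4S)-2-tert-butyl-5-oxo-1,3-dioxolan-4-yl]-12-[(tert-butyldiphenylsilyl)oxy]dodecanoic acid
Conditions: t-BuCHO (3 equiv), p-TsOH·H2O (5 mol %), pentane, reflux, Dean–Stark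
Reagents that add atoms: pivalaldehyde (2,2-dimethylpropanal), CC(C)(C)C=O
Why: Seebach acetalization under equilibrating acid catalysis should close the five-membered dioxolanone on the α-hydroxy acid (favoured over the six-membered ring with the β-carboxyl) and set the new acetal centre cis to the ring substituent by thermodynamic control from the existing (S) centre.

Step 6
Reactants: 8 (2R)-2-[(2S,4S)-2-tert-butyl-5-oxo-1,3-dioxolan-4-yl]-12-[(tert-butyldiphenylsilyl)oxy]dodecanoic acid
Product: 10 (2R)-2-{(2S,4S)-2-tert-butyl-5-oxo-4-[2-(phenylsulfinyl)ethyl]-1,3-dioxolan-4-yl}-12-[(tert-butyldiphenylsilyl)oxy]dodecanoic acid, via dilithium carboxylate enolate 9 (not isolated)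
Conditions: LiN(SiMe3)2 (2.2 equiv), THF, −78 °C; phenyl vinyl sulfoxide (1.5 equiv), −78 to −30 °C; AcOH
Reagents that add atoms: phenyl vinyl sulfoxide, C=CS(=O)c1ccccc1
Why: Self-regeneration of stereocentres: the carboxylate shields the side-chain α-hydrogen and the dioxolanone enolate should undergo Michael addition to the vinyl sulfoxide (a vinyl cation equivalent) on the face trans to the tert-butyl group, so the new C–C bond takes the place of the former hydrogen and the quaternary centre forms with net retention.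

Step 7
Reactants: 10 (2R)-2-{(2S,4S)-2-tert-butyl-5-oxo-4-[2-(phenylsulfinyl)ethyl]-1,3-dioxolan-4-yl}-12-[(tert-butyldiphenylsilyl)oxy]dodecanoic acid
Product: 11 (2R)-2-[(2S,4S)-2-tert-butyl-4-ethenyl-5-oxo-1,3-dioxolan-4-yl]-12-[(tert-butyldiphenylsilyl)oxy]dodecanoic acid
Conditions: toluene, 120 °C, sealed tube
Reagents that add atoms: none
Why: Thermal syn-elimination of the sulfoxide (Ei), whose only β-hydrogens lie on the carbon attached to the quaternary centre, should unveil the vinyl group without touching a stereocentre.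

Step 8
Reactants: 11 (2R)-2-[(2S,4S)-2-tert-butyl-4-ethenyl-5-oxo-1,3-dioxolan-4-yl]-12-[(tert-butyldiphenylsilyl)oxy]dodecanoic acid
Product: 12 (2S,3R)-3-{10-[(tert-butyldiphenylsilyl)oxy]decyl}-2-ethenyl-2-hydroxybutanedioic acid
Conditions: LiOH·H2O (3 equiv), THF/H2O, 0 °C to rt; then 1 M HCl to pH 2–3 at 0 °C
Reagents that add atoms: lithium hydroxide, [Li+].[OH-]
Why: Saponification of the acylal-type lactone gives a hemiacetal that should collapse with loss of pivalaldehyde, freeing the tertiary alcohol and the second acid with no bond to a stereocentre broken.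

Step 9
Reactants: 12 (2S,3R)-3-{10-[(tert-butyldiphenylsilyl)oxy]decyl}-2-ethenyl-2-hydroxybutanedioic acid
Product: 13 dibenzyl (2S,3R)-3-{10-[(tert-butyldiphenylsilyl)oxy]decyl}-2-ethenyl-2-hydroxybutanedioate
Conditions: BnBr (2.4 equiv), KHCO3 (3 equiv), DMF, rt
Reagents that add atoms: benzyl bromide, BrCc1ccccc1
Why: SN2 O-alkylation of both carboxylates with a mild bicarbonate base should leave the tertiary alcohol untouched and avoid retro-aldol cleavage.

Step 10
Reactants: 13 dibenzyl (2S,3R)-3-{10-[(tert-butyldiphenylsilyl)oxy]decyl}-2-ethenyl-2-hydroxybutanedioate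
Product: 14 dibenzyl (2S,3R)-3-{10-[(tert-butyldiphenylsilyl)oxy]decyl}-2-ethenyl-2-(formyloxy)butanedioate
Conditions: HCO2H/Ac2O (preformed acetic formic anhydride, 5 equiv), pyridine, DMAP (10 mol %), CH2Cl2, 0 °C to rt
Reagents that add atoms: acetic formic anhydride, CC(=O)OC=O
Why: DMAP-catalysed acyl transfer from the mixed anhydride should deliver the small, more electrophilic formyl group selectively to the hindered tertiary alcohol (O-formylation).

Step 11
Reactants: 14 dibenzyl (2S,3R)-3-{10-[(tert-butyldiphenylsilyl)oxy]decyl}-2-ethenyl-2-(formyloxy)butanedioate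
Product: 15 benzyl (2S)-2-[(2R)-1-(benzyloxy)-12-[(tert-butyldiphenylsilyl)oxy]-1-oxododecan-2-yl]-5-oxooxolane-2-carboxylate
Conditions: Ru3(CO)12 (5 mol %), n-Bu4NI (15 mol %), toluene/DMSO (4:1), CO (1 atm), 140 °C, sealed tube
Reagents that add atoms: none
Why: Proposed new method: oxidative addition of the formyl C–H bond of the tertiary formate to a halide-activated zerovalent ruthenium carbonyl should give an alkoxycarbonyl ruthenium hydride, the neighbouring vinyl group should insert into Ru–H with ruthenium at the terminal carbon to give a six-membered oxaruthenacycle, and acyl–alkyl reductive elimination should then forge the CH2–C(=O) bond and release the γ-lactone; the closest known reaction types are the Ru3(CO)12-catalysed intramolecular hydrocarbamoylation of N-allyl formamides to pyrrolidin-2-ones and the chelation-assisted ruthenium-catalysed hydroesterification of alkenes with formates. The five-membered ring is closed in a formally 5-endo-trig sense (both alkene carbons become ring atoms), which is feasible because the C–C bond comes from reductive elimination out of the six-membered metallacycle and not from a direct attack. No new stereocentre is formed, and the quaternary C2 and the side-chain centre are spectators under these neutral conditions. The step needs linear regioselectivity and chemoselectivity for C–H addition over decarbonylation, allylic C–O ionization and alkene isomerization: the branched mode would give a strained β-lactone with ruthenium next to the quaternary carbon, the CO atmosphere holds back decarbonylation (and any liberated alcohol can converge on the same lactone through a ruthenium hydride/CO pathway), the ester on the carbinol carbon disfavours ionization, and the fully substituted carbinol carbon leaves no allylic hydrogen for isomerization.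

Step 12
Reactants: 15 benzyl (2S)-2-[(2R)-1-(benzyloxy)-12-[(tert-butyldiphenylsilyl)oxy]-1-oxododecan-2-yl]-5-oxooxolane-2-carboxylate
Product: 16 benzyl (2S)-2-[(2R)-1-(benzyloxy)-12-hydroxy-1-oxododecan-2-yl]-5-oxooxolane-2-carboxylate
Conditions: HF·pyridine, THF/pyridine, 0 °C to rt
Reagents that add atoms: none
Why: Fluoride-induced cleavage of the silyl ether under non-basic conditions should free the primary alcohol while avoiding base-induced β-elimination of the lactone oxygen next to the benzyl ester.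

Step 13
Reactants: 17 (R)-malic acid
Product: 18 (3R)-2,5-dioxooxolan-3-yl trifluoroacetate
Conditions: (CF3CO)2O (4 equiv), neat, 0 °C to rt; evaporate
Reagents that add atoms: trifluoroacetic anhydride, O=C(OC(=O)C(F)(F)F)C(F)(F)F
Why: Trifluoroacetic anhydride should dehydrate the 1,4-diacid to the cyclic anhydride and acylate the hydroxyl in one operation under non-enolizing acidic conditions, so the stereocentre is retained.

Step 14
Reactants: 16 benzyl (2S)-2-[(2R)-1-(benzyloxy)-12-hydroxy-1-oxododecan-2-yl]-5-oxooxolane-2-carboxylate; 18 (3R)-2,5-dioxooxolan-3-yl trifluoroacetate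
Product: 20 (3R)-4-({(11R)-12-(benzyloxy)-11-[(2S)-2-[(benzyloxy)carbonyl]-5-oxooxolan-2-yl]-12-oxododecyl}oxy)-3-hydroxy-4-oxobutanoic acid, via O-trifluoroacetyl ester acid 19 (not isolated)
Conditions: 18 (1.5 equiv), CH2Cl2, 0 °C to rt; then THF/pH 7 phosphate buffer, rt
Reagents that add atoms: none
Why: Regioselective alcoholysis of the unsymmetrical cyclic anhydride at the carbonyl next to the electron-withdrawing trifluoroacetoxy group should give the 1-ester with the 4-carboxylic acid free, and the labile trifluoroacetate is hydrolysed in the buffered work-up.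

Step 15
Reactants: 20 (3R)-4-({(11R)-12-(benzyloxy)-11-[(2S)-2-[(benzyloxy)carbonyl]-5-oxooxolan-2-yl]-12-oxododecyl}oxy)-3-hydroxy-4-oxobutanoic acid
Product: 21 (3R)-4-({(11R)-11-carboxy-11-[(2S)-2-carboxy-5-oxooxolan-2-yl]undecyl}oxy)-3-hydroxy-4-oxobutanoic acid
Conditions: H2 (1 atm), 10% Pd/C, EtOAc, rt
Reagents that add atoms: none
Why: Catalytic hydrogenolysis should cleave only the two benzyl esters under neutral conditions, leaving the lactone, the alkyl malate ester and all stereocentres untouched.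

**Compound list**
1 | 10-bromodecan-1-ol | OCCCCCCCCCCBr | starting material
2 | [(10-bromodecyl)oxy](tert-butyl)diphenylsilane | BrCCCCCCCCCCO[Si](c1ccccc1)(c1ccccc1)C(C)(C)C | intermediate
3 | tert-butyl[(10-iododecyl)oxy]diphenylsilane | ICCCCCCCCCCO[Si](c1ccccc1)(c1ccccc1)C(C)(C)C | intermediate
4 | diethyl (S)-malate | CCOC(=O)C[C@H](O)C(=O)OCC | starting material
5 | dilithium alkoxide enolate of diethyl (S)-malate | [Li+].[Li+].CCOC([O-])=C[C@H]([O-])C(=O)OCC | intermediate
6 | diethyl (2S,3R)-3-{10-[(tert-butyldiphenylsilyl)oxy]decyl}-2-hydroxybutanedioate | CCOC(=O)[C@@H](O)[C@@H](CCCCCCCCCCO[Si](c1ccccc1)(c1ccccc1)C(C)(C)C)C(=O)OCC | intermediate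
7 | (2S,3R)-3-{10-[(tert-butyldiphenylsilyl)oxy]decyl}-2-hydroxybutanedioic acid | OC(=O)[C@@H](O)[C@@H](CCCCCCCCCCO[Si](c1ccccc1)(c1ccccc1)C(C)(C)C)C(=O)O | intermediate
8 | (2R)-2-[(2S,4S)-2-tert-butyl-5-oxo-1,3-dioxolan-4-yl]-12-[(tert-butyldiphenylsilyl)oxy]dodecanoic acid | OC(=O)[C@H](CCCCCCCCCCO[Si](c1ccccc1)(c1ccccc1)C(C)(C)C)[C@@H]1O[C@H](C(C)(C)C)OC1=O | intermediate
9 | dilithium carboxylate enolate of 8 | [Li+].[Li+].[O-]C(=O)[C@H](CCCCCCCCCCO[Si](c1ccccc1)(c1ccccc1)C(C)(C)C)C1=C([O-])O[C@@H](C(C)(C)C)O1 | intermediate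
10 | (2R)-2-{(2S,4S)-2-tert-butyl-5-oxo-4-[2-(phenylsulfinyl)ethyl]-1,3-dioxolan-4-yl}-12-[(tert-butyldiphenylsilyl)oxy]dodecanoic acid (sulfur epimers) | OC(=O)[C@H](CCCCCCCCCCO[Si](c1ccccc1)(c1ccccc1)C(C)(C)C)[C@]1(CCS(=O)c2ccccc2)O[C@H](C(C)(C)C)OC1=O | intermediate
11 | (2R)-2-[(2S,4S)-2-tert-butyl-4-ethenyl-5-oxo-1,3-dioxolan-4-yl]-12-[(tert-butyldiphenylsilyl)oxy]dodecanoic acid | OC(=O)[C@H](CCCCCCCCCCO[Si](c1ccccc1)(c1ccccc1)C(C)(C)C)[C@]1(C=C)O[C@H](C(C)(C)C)OC1=O | intermediate
12 | (2S,3R)-3-{10-[(tert-butyldiphenylsilyl)oxy]decyl}-2-ethenyl-2-hydroxybutanedioic acid | OC(=O)[C@H](CCCCCCCCCCO[Si](c1ccccc1)(c1ccccc1)C(C)(C)C)[C@@](O)(C=C)C(=O)O | intermediate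
13 | dibenzyl (2S,3R)-3-{10-[(tert-butyldiphenylsilyl)oxy]decyl}-2-ethenyl-2-hydroxybutanedioate | O=C(OCc1ccccc1)[C@H](CCCCCCCCCCO[Si](c1ccccc1)(c1ccccc1)C(C)(C)C)[C@@](O)(C=C)C(=O)OCc1ccccc1 | intermediate
14 | dibenzyl (2S,3R)-3-{10-[(tert-butyldiphenylsilyl)oxy]decyl}-2-ethenyl-2-(formyloxy)butanedioate | O=C(OCc1ccccc1)[C@H](CCCCCCCCCCO[Si](c1ccccc1)(c1ccccc1)C(C)(C)C)[C@@](OC=O)(C=C)C(=O)OCc1ccccc1 | intermediate
15 | benzyl (2S)-2-[(2R)-1-(benzyloxy)-12-[(tert-butyldiphenylsilyl)oxy]-1-oxododecan-2-yl]-5-oxooxolane-2-carboxylate | O=C(OCc1ccccc1)[C@H](CCCCCCCCCCO[Si](c1ccccc1)(c1ccccc1)C(C)(C)C)[C@]1(C(=O)OCc2ccccc2)CCC(=O)O1 | intermediate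
16 | benzyl (2S)-2-[(2R)-1-(benzyloxy)-12-hydroxy-1-oxododecan-2-yl]-5-oxooxolane-2-carboxylate | O=C(OCc1ccccc1)[C@H](CCCCCCCCCCO)[C@]1(C(=O)OCc2ccccc2)CCC(=O)O1 | intermediate
17 | (R)-malic acid | OC(=O)C[C@@H](O)C(=O)O | starting material
18 | (3R)-2,5-dioxooxolan-3-yl trifluoroacetate | O=C1C[C@@H](OC(=O)C(F)(F)F)C(=O)O1 | intermediate
19 | (3R)-4-({(11R)-12-(benzyloxy)-11-[(2S)-2-[(benzyloxy)carbonyl]-5-oxooxolan-2-yl]-12-oxododecyl}oxy)-4-oxo-3-(trifluoroacetoxy)butanoic acid | O=C(O)C[C@@H](OC(=O)C(F)(F)F)C(=O)OCCCCCCCCCC[C@@H](C(=O)OCc1ccccc1)[C@]1(C(=O)OCc2ccccc2)CCC(=O)O1 | intermediate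
20 | (3R)-4-({(11R)-12-(benzyloxy)-11-[(2S)-2-[(benzyloxy)carbonyl]-5-oxooxolan-2-yl]-12-oxododecyl}oxy)-3-hydroxy-4-oxobutanoic acid | O=C(O)C[C@@H](O)C(=O)OCCCCCCCCCC[C@@H](C(=O)OCc1ccccc1)[C@]1(C(=O)OCc2ccccc2)CCC(=O)O1 | intermediate
21 | (3R)-4-({(11R)-11-carboxy-11-[(2S)-2-carboxy-5-oxooxolan-2-yl]undecyl}oxy)-3-hydroxy-4-oxobutanoic acid | O=C(O)C[C@@H](O)C(=O)OCCCCCCCCCC[C@@H](C(=O)O)[C@]1(C(=O)O)CCC(=O)O1 | target

**Step count and risks**
Total steps: 15. Longest linear sequence: 14 steps (steps 1 to 12, then 14 and 15); step 13 is a one-step side branch that supplies 18.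

Step 11 (proposed new method) is the riskiest. The formyl C–H addition may lose out to decarbonylation of the formate, to ionization or β-elimination at the tertiary allylic C–O bond, or the catalyst may simply not turn over. The fallback sets out from alcohol 13, so that step 10 is skipped, and uses known chemistry. Linear-selective hydroformylation of the vinyl group (Rh(acac)(CO)2, Xantphos, CO/H2, toluene, 80 °C) should give an aldehyde that is trapped by the tertiary hydroxyl as the lactol benzyl (2S)-2-[(2R)-1-(benzyloxy)-12-[(tert-butyldiphenylsilyl)oxy]-1-oxododecan-2-yl]-5-hydroxyoxolane-2-carboxylate F1 (mixture of anomers). Oxidation of the lactol (TEMPO cat., PhI(OAc)2, CH2Cl2, rt) comes back to the route at lactone 15.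

Step 6 is the second risk. Conjugate addition of the hindered, tetrasubstituted enolate to the weakly electrophilic vinyl sulfoxide may be slow, so that decomposition of the enolate on warming wins. The fallback sets out from 8: the same dianion is alkylated with allyl bromide, with the same approach trans to the tert-butyl group, to give (2R)-2-[(2S,4S)-2-tert-butyl-5-oxo-4-(prop-2-en-1-yl)-1,3-dioxolan-4-yl]-12-[(tert-butyldiphenylsilyl)oxy]dodecanoic acid F2. The allyl group is then isomerized (RuHCl(CO)(PPh3)3, toluene, 80 °C) to (2R)-2-{(2S,4S)-2-tert-butyl-5-oxo-4-[(1E)-prop-1-en-1-yl]-1,3-dioxolan-4-yl}-12-[(tert-butyldiphenylsilyl)oxy]dodecanoic acid F3. Ethenolysis (second-generation Hoveyda–Grubbs catalyst, ethylene, CH2Cl2, 40 °C) trims this to the vinyl compound and comes back to the route at 11, replacing steps 6 and 7.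

Step 3 is the third risk. SN2 alkylation of the dianion by an unactivated primary iodide may be slow relative to proton transfer and decomposition on warming, giving low conversion, dialkylation or elimination of HI. The fallback sets out from 4: allylation with allyl bromide under the same conditions should give diethyl (2S,3R)-2-hydroxy-3-(prop-2-en-1-yl)butanedioate F4. Cross-metathesis (second-generation Grubbs catalyst, CH2Cl2, 40 °C) with tert-butyl(non-8-en-1-yloxy)diphenylsilane F5 (from commercial non-8-en-1-ol, TBDPSCl, imidazole) should give diethyl (2S,3R)-3-{(2E)-10-[(tert-butyldiphenylsilyl)oxy]dec-2-en-1-yl}-2-hydroxybutanedioate F6. Hydrogenation of the alkene (H2, 10% Pd/C, EtOAc) comes back to the route at 6.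

**Further compounds**
F1 | step 11 | benzyl (2S)-2-[(2R)-1-(benzyloxy)-12-[(tert-butyldiphenylsilyl)oxy]-1-oxododecan-2-yl]-5-hydroxyoxolane-2-carboxylate | O=C(OCc1ccccc1)[C@H](CCCCCCCCCCO[Si](c1ccccc1)(c1ccccc1)C(C)(C)C)[C@]1(C(=O)OCc2ccccc2)CCC(O)O1
F2 | step 6 | (2R)-2-[(2S,4S)-2-tert-butyl-5-oxo-4-(prop-2-en-1-yl)-1,3-dioxolan-4-yl]-12-[(tert-butyldiphenylsilyl)oxy]dodecanoic acid | OC(=O)[C@H](CCCCCCCCCCO[Si](c1ccccc1)(c1ccccc1)C(C)(C)C)[C@]1(CC=C)O[C@H](C(C)(C)C)OC1=O
F3 | step 6 | (2R)-2-{(2S,4S)-2-tert-butyl-5-oxo-4-[(1E)-prop-1-en-1-yl]-1,3-dioxolan-4-yl}-12-[(tert-butyldiphenylsilyl)oxy]dodecanoic acid | OC(=O)[C@H](CCCCCCCCCCO[Si](c1ccccc1)(c1ccccc1)C(C)(C)C)[C@]1(/C=C/C)O[C@H](C(C)(C)C)OC1=O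
F4 | step 3 | diethyl (2S,3R)-2-hydroxy-3-(prop-2-en-1-yl)butanedioate | CCOC(=O)[C@@H](O)[C@@H](CC=C)C(=O)OCC
F5 | step 3 | tert-butyl(non-8-en-1-yloxy)diphenylsilane | C=CCCCCCCCO[Si](c1ccccc1)(c1ccccc1)C(C)(C)C
F6 | step 3 | diethyl (2S,3R)-3-{(2E)-10-[(tert-butyldiphenylsilyl)oxy]dec-2-en-1-yl}-2-hydroxybutanedioate | CCOC(=O)[C@@H](O)[C@@H](C/C=C/CCCCCCCO[Si](c1ccccc1)(c1ccccc1)C(C)(C)C)C(=O)OCC
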